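**Retrosynthetic overview**

1. The angelate is attached last, at the only secondary hydroxyl of (13R)-labd-14-ene-6α,8α,13-triol. That triol comes from a 13-O-silyl labda-7,14-dien-6-one by α-face epoxidation of C7=C8 and reduction with SmI2.
2. Ring B of this enone is cut at C5–C6 and C9–C10. This gives 2,6,6-trimethylcyclohex-1-enyllithium (ring A, C5 the carbanion, C10 the far end of C5=C10) and a 3-methyl-4-alkylcyclobut-2-enone that holds C6–C7–C8–C9 with the side chain on C9.
3. Enabling feature: ring B sits at the oxidation level of a 3-methylcyclohex-2-enone (C6=O, C7=C8 with the C8 methyl), flanked by C5 and the quaternary C10 of ring A. 1,2-Addition at C6, 4π opening of the temporary C6–C9 bond and 6π closure C9–C10 build exactly this ring.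
4. Ring order: ring A is bought as 2,2,6-trimethylcyclohexanone. The temporary four-membered ring is assembled from (R)-linalool (C8 and C11 to C16, with C13), diazomethane (C9), ethoxyacetylene (C6, C7) and MeLi (the C8 methyl). Ring B closes in the key step.
5. Stereochemistry: C13 comes from the chiral pool, the cis C9/C10 relationship from the disrotatory closure, and C5, C8 and C6 from substrate control on the trans-decalin. The closure cannot sense C13, so the natural-decalin diastereomer is selected by crystallization at the triol stage.

Key step: step 7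

Remark: C13 lies three carbons from C9 and cannot bias the ring closure of step 7, so the products of steps 7, 8 and 9 are expected as pairs with the diastereomer that has the antipodal decalin (13R retained); each number, name and SMILES stands for the natural-decalin member, the only one that leads to the target, and the pair is split in step 10.

**Route**

Step 1
Reactants: 1 (R)-(−)-linalool
Product: 2 (3R)-3-(tert-butyldimethylsilyloxy)-3,7-dimethylocta-1,6-diene
Conditions: TBSOTf, 2,6-lutidine, CH2Cl2, −78 °C to 0 °C
Reagents that add atoms: tert-butyldimethylsilyl trifluoromethanesulfonate, CC(C)(C)[Si](C)(C)OS(=O)(=O)C(F)(F)F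
Why: Silyl ether formation at the tertiary allylic alcohol with the silyl triflate and a hindered base masks the only acidic site for the organolithium steps and leaves C13 untouched.

Step 2
Reactants: 2 (3R)-3-(tert-butyldimethylsilyloxy)-3,7-dimethylocta-1,6-diene
Product: 4 (4R)-4-(tert-butyldimethylsilyloxy)-4-methylhex-5-enoic acid, via aldehyde 3 (not isolated)
Conditions: O3, CH2Cl2/MeOH, Sudan Red 7B, −78 °C; Me2S, −78 °C to rt; then NaClO2, NaH2PO4, 2-methyl-2-butene, t-BuOH/H2O, 0 °C to rt
Reagents that add atoms: ozone, [O-][O+]=O; sodium chlorite, [Na+].[O-]Cl=O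
Why: Ozonolysis stopped at the indicator end point should cleave the electron-rich trisubstituted double bond in preference to the vinyl group next to the silyloxy-bearing quaternary carbon, and Pinnick oxidation of the crude aldehyde gives the acid without touching the vinyl group or C13.

Step 3
Reactants: 4 (4R)-4-(tert-butyldimethylsilyloxy)-4-methylhex-5-enoic acid
Product: 6 (5R)-5-(tert-butyldimethylsilyloxy)-1-diazo-5-methylhept-6-en-2-one, via mixed anhydride 5 (not isolated)
Conditions: i-BuOCOCl, N-methylmorpholine, THF, −15 °C; then CH2N2, Et2O, 0 °C to rt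
Reagents that add atoms: diazomethane, C=[N+]=[N-]
Why: Mixed-anhydride activation and acylation of diazomethane (first stage of an Arndt–Eistert homologation) run under near-neutral conditions that the tertiary allylic silyl ether tolerates.

Step 4
Reactants: 6 (5R)-5-(tert-butyldimethylsilyloxy)-1-diazo-5-methylhept-6-en-2-one; 7 ethoxyacetylene
Product: 9 3-ethoxy-4-[(3R)-3-(tert-butyldimethylsilyloxy)-3-methylpent-4-enyl]cyclobut-2-en-1-one, via ketene 8 (not isolated)
Conditions: hν (365 nm), 7 (5 equiv), CH2Cl2, 0 °C to rt
Reagents that add atoms: none
Why: Photochemical Wolff rearrangement gives alkylketene 8, which is intercepted by [2+2] cycloaddition with the electron-rich alkyne 7 (ketene carbonyl carbon to the unsubstituted alkyne carbon) to give the 3-ethoxycyclobutenone as both epimers at the new ring stereocentre, which is harmless because step 7 erases that centre.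

Step 5
Reactants: 9 3-ethoxy-4-[(3R)-3-(tert-butyldimethylsilyloxy)-3-methylpent-4-enyl]cyclobut-2-en-1-one
Product: 11 3-methyl-4-[(3R)-3-(tert-butyldimethylsilyloxy)-3-methylpent-4-enyl]cyclobut-2-en-1-one, via alkoxide 10 (not isolated)
Conditions: MeLi, Et2O, −78 °C; then 0.5 M HCl, THF, 0 °C, short contact
Reagents that add atoms: methyllithium, [Li]C; water, O
Why: 1,2-Addition of MeLi to the vinylogous ester carbonyl followed by acid-induced hydrolysis and dehydration (Stork–Danheiser transposition) places the methyl group on the ring double bond and the carbonyl on the former enol ether carbon, while the ring C–H next to the carbonyl of 9 is not acidic because its enolate would be an antiaromatic cyclobutadienolate.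

Step 6
Reactants: 12 2,2,6-trimethylcyclohexanone
Product: 13 2,2,6-trimethylcyclohexanone 2,4,6-triisopropylbenzenesulfonylhydrazone
Conditions: 2,4,6-triisopropylbenzenesulfonyl hydrazide, HCl (cat.), THF, rt
Reagents that add atoms: 2,4,6-triisopropylbenzenesulfonyl hydrazide, CC(C)c1cc(C(C)C)c(S(=O)(=O)NN)c(C(C)C)c1
Why: Acid-catalysed hydrazone formation on the hindered ketone gives the Shapiro precursor, whose single α-hydrogen fixes the position of the future C5=C10 double bond.

Step 7
Reactants: 13 2,2,6-trimethylcyclohexanone 2,4,6-triisopropylbenzenesulfonylhydrazone; 11 3-methyl-4-[(3R)-3-(tert-butyldimethylsilyloxy)-3-methylpent-4-enyl]cyclobut-2-en-1-one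
Product: 18 (13R)-13-(tert-butyldimethylsilyloxy)labda-7,14-dien-6-one, via alkenyllithium 14 (not isolated), via cyclobutenolate 15 (not isolated), via trienolate 16 (not isolated), via dienolate 17 (not isolated)
Conditions: 13, n-BuLi (2.2 equiv), TMEDA, THF/hexane, −78 °C to 0 °C; then 11, THF, −78 °C to rt; NH4Cl (aq)
Reagents that add atoms: none
Why: The Shapiro reaction of 13 gives alkenyllithium 14, which adds 1,2 to the strained carbonyl of 11 on the face away from the ring substituent (C5–C6), and cyclobutenolate 15 then opens in an alkoxide-accelerated conrotatory 4π process with the oxido group turning outward, which breaks the temporary C6–C9 bond and places the cyclohexenyl group and the side chain on the inside of trienolate 16. Trienolate 16 closes ring B by a thermal disrotatory 6π electrocyclization (six-membered ring, equally a 6-endo vinylogous conjugate addition of C9 to C10) that forms C9–C10 and the quaternary centre, and dienolate 17 is protonated at C5 on work-up; the closest known reaction type is the ring expansion of cyclobutenones to cyclohex-2-enones by alkenyllithium addition, oxy-anion-accelerated 4π opening and 6π closure. C9 and C10 are set together, since disrotation brings the two inside groups (C10 methyl and C9 side chain) cis as in the target, and both ring epimers of 11 converge because C9 is trigonal in 16; C5 is set by protonation of 17 and, being enolizable next to C6=O, settles in the more stable trans ring fusion. The sense of the closure relative to the remote C13 centre is not controlled, so 18 is expected together with a comparable amount of its diastereomer of antipodal decalin configuration, which is carried along and removed in step 10. The step needs 1,2- over 1,4-addition (hard alkenyllithium, low temperature, strained ketone) and closure through C9 and not through the C8 methyl carbon, which the four-membered ring secures because only C9 is released as the trienolate terminus.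

Step 8
Reactants: 18 (13R)-13-(tert-butyldimethylsilyloxy)labda-7,14-dien-6-one
Product: 19 (13R)-13-(tert-butyldimethylsilyloxy)-7α,8α-epoxylabd-14-en-6-one
Conditions: H2O2 (30% aq), NaOH, MeOH/THF, 0 °C to rt
Reagents that add atoms: hydrogen peroxide, OO
Why: Weitz–Scheffer epoxidation (as for isophorone) touches only the enone double bond, and hydroperoxide should add to C8 from the α-face because the β-face is blocked by the axial C10 methyl group, which sets C8 with its methyl group β.

Step 9
Reactants: 19 (13R)-13-(tert-butyldimethylsilyloxy)-7α,8α-epoxylabd-14-en-6-one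
Product: 21 (13R)-13-(tert-butyldimethylsilyloxy)labd-14-ene-6α,8α-diol, via hydroxy ketone 20 (not isolated)
Conditions: SmI2 (5 equiv), THF/MeOH, −78 °C; then H2O, 0 °C to rt
Reagents that add atoms: none
Why: SmI2 reduction of the α,β-epoxy ketone cleaves the C7–O bond to β-hydroxy ketone 20 with C8 untouched, and further electron-transfer reduction of the ketone with the SmI2/H2O couple should give the equatorial 6α-alcohol, since the oxygen-bound samarium avoids the β-face that three axial methyl groups shield (dissolving-metal-type control) and no hydride has to approach that face.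

Step 10
Reactants: 21 (13R)-13-(tert-butyldimethylsilyloxy)labd-14-ene-6α,8α-diol
Product: 22 (13R)-labd-14-ene-6α,8α,13-triol
Conditions: n-Bu4NF, THF, 50 °C; then fractional crystallization (hexane/EtOAc) or chromatography on silica
Reagents that add atoms: none
Why: Fluoride-induced desilylation frees the tertiary alcohol, and 22 should then be separable from the triol of the antipodal-decalin series, because the two differ like sclareol and its C13 epimer in the relation between C13 and the 8-hydroxy decalin core.

Step 11
Reactants: 22 (13R)-labd-14-ene-6α,8α,13-triol; 23 angelic acid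
Product: 25 6α-angeloyloxysclareol (CNP0203829.1), via mixed anhydride 24 (not isolated)
Conditions: 23, 2,4,6-trichlorobenzoyl chloride, Et3N, toluene, rt; then 22, 75 °C
Reagents that add atoms: none
Why: Yamaguchi esterification through mixed anhydride 24 should acylate only the secondary 6α-hydroxyl (the other two hydroxyls are tertiary), and the absence of a nucleophilic amine catalyst should keep the (Z)-geometry of the angelate.

**Compound list**

1 | (R)-(−)-linalool, (3R)-3,7-dimethylocta-1,6-dien-3-ol | C=C[C@](C)(O)CCC=C(C)C | starting material
2 | (3R)-3-(tert-butyldimethylsilyloxy)-3,7-dimethylocta-1,6-diene | C=C[C@](C)(O[Si](C)(C)C(C)(C)C)CCC=C(C)C | intermediate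
3 | (4R)-4-(tert-butyldimethylsilyloxy)-4-methylhex-5-enal | C=C[C@](C)(O[Si](C)(C)C(C)(C)C)CCC=O | intermediate
4 | (4R)-4-(tert-butyldimethylsilyloxy)-4-methylhex-5-enoic acid | C=C[C@](C)(O[Si](C)(C)C(C)(C)C)CCC(=O)O | intermediate
5 | isobutyl carbonic mixed anhydride of 4 | C=C[C@](C)(O[Si](C)(C)C(C)(C)C)CCC(=O)OC(=O)OCC(C)C | intermediate
6 | (5R)-5-(tert-butyldimethylsilyloxy)-1-diazo-5-methylhept-6-en-2-one | C=C[C@](C)(O[Si](C)(C)C(C)(C)C)CCC(=O)C=[N+]=[N-] | intermediate
7 | ethoxyacetylene | C#COCC | starting material
8 | (5R)-5-(tert-butyldimethylsilyloxy)-5-methylhepta-1,6-dien-1-one (alkylketene) | C=C[C@](C)(O[Si](C)(C)C(C)(C)C)CCC=C=O | intermediate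
9 | 3-ethoxy-4-[(3R)-3-(tert-butyldimethylsilyloxy)-3-methylpent-4-enyl]cyclobut-2-en-1-one (both epimers at the ring carbon that bears the side chain) | C=C[C@](C)(O[Si](C)(C)C(C)(C)C)CCC1C(=O)C=C1OCC | intermediate
10 | lithium 3-ethoxy-1-methyl-4-[(3R)-3-(tert-butyldimethylsilyloxy)-3-methylpent-4-enyl]cyclobut-2-en-1-olate | C=C[C@](C)(O[Si](C)(C)C(C)(C)C)CCC1C(C)([O-])C=C1OCC.[Li+] | intermediate
11 | 3-methyl-4-[(3R)-3-(tert-butyldimethylsilyloxy)-3-methylpent-4-enyl]cyclobut-2-en-1-one (both epimers at the ring carbon that bears the side chain) | C=C[C@](C)(O[Si](C)(C)C(C)(C)C)CCC1C(=O)C=C1C | intermediate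
12 | 2,2,6-trimethylcyclohexanone (racemic) | CC1CCCC(C)(C)C1=O | starting material
13 | 2,2,6-trimethylcyclohexanone 2,4,6-triisopropylbenzenesulfonylhydrazone | CC1CCCC(C)(C)C1=NNS(=O)(=O)c1c(C(C)C)cc(C(C)C)cc1C(C)C | intermediate
14 | 2,6,6-trimethylcyclohex-1-enyllithium | [Li]C1=C(C)CCCC1(C)C | intermediate
15 | lithium 3-methyl-4-[(3R)-3-(tert-butyldimethylsilyloxy)-3-methylpent-4-enyl]-1-(2,6,6-trimethylcyclohex-1-enyl)cyclobut-2-en-1-olate (oxido group cis to the side chain on the four-membered ring, both ring antipodes) | C=C[C@](C)(O[Si](C)(C)C(C)(C)C)CCC1C(C)=CC1([O-])C2=C(C)CCCC2(C)C.[Li+] | intermediate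
16 | lithium trienolate from ring opening of 15 (cyclohexenyl group cis to C8 across C6=C7, side chain cis to C7 across C8=C9) | C=C[C@](C)(O[Si](C)(C)C(C)(C)C)CC/C=C(C)\C=C(\[O-])C1=C(C)CCCC1(C)C.[Li+] | intermediate
17 | lithium (13R)-13-(tert-butyldimethylsilyloxy)labda-5,7,14-trien-6-olate (C9 side chain cis to the C10 methyl group) | C=C[C@](C)(O[Si](C)(C)C(C)(C)C)CC[C@@H]1[C@@]2(C)CCCC(C)(C)C2=C([O-])C=C1C.[Li+] | intermediate
18 | (13R)-13-(tert-butyldimethylsilyloxy)labda-7,14-dien-6-one (5α-H, 9α-H, 10β-methyl) | C=C[C@](C)(O[Si](C)(C)C(C)(C)C)CC[C@@H]1[C@@]2(C)CCCC(C)(C)[C@@H]2C(=O)C=C1C | intermediate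
19 | (13R)-13-(tert-butyldimethylsilyloxy)-7α,8α-epoxylabd-14-en-6-one | C=C[C@](C)(O[Si](C)(C)C(C)(C)C)CC[C@@H]1[C@@]2(C)CCCC(C)(C)[C@@H]2C(=O)[C@@H]3[C@@]1(C)O3 | intermediate
20 | (13R)-13-(tert-butyldimethylsilyloxy)-8α-hydroxylabd-14-en-6-one | C=C[C@](C)(O[Si](C)(C)C(C)(C)C)CC[C@@H]1[C@@]2(C)CCCC(C)(C)[C@@H]2C(=O)C[C@@]1(C)O | intermediate
21 | (13R)-13-(tert-butyldimethylsilyloxy)labd-14-ene-6α,8α-diol | C=C[C@](C)(O[Si](C)(C)C(C)(C)C)CC[C@@H]1[C@@]2(C)CCCC(C)(C)[C@@H]2[C@@H](O)C[C@@]1(C)O | intermediate
22 | (13R)-labd-14-ene-6α,8α,13-triol (6α-hydroxysclareol) | C=C[C@](C)(O)CC[C@@H]1[C@@]2(C)CCCC(C)(C)[C@@H]2[C@@H](O)C[C@@]1(C)O | intermediate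
23 | angelic acid, (Z)-2-methylbut-2-enoic acid | C/C=C(/C)C(=O)O | starting material
24 | angelic 2,4,6-trichlorobenzoic anhydride | C/C=C(/C)C(=O)OC(=O)c1c(Cl)cc(Cl)cc1Cl | intermediate
25 | 6α-angeloyloxysclareol, (13R)-6α-[(Z)-2-methylbut-2-enoyloxy]labd-14-ene-8α,13-diol (CNP0203829.1) | C=C[C@](C)(O)CC[C@@H]1[C@@]2(C)CCCC(C)(C)[C@@H]2[C@@H](OC(=O)/C(C)=C\C)C[C@@]1(C)O | target

**Step count and risks**

Total step count: 11. Longest linear sequence: 10 steps (steps 1 to 5 and 7 to 11, from (R)-linalool).

The three steps most likely to fail are steps 7, 9 and 10.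

In step 7 the hindered alkenyllithium 14 may act as a base towards the C8 methyl group of 11 instead of adding to the carbonyl, or proton transfer in the lithium trienolate 16 may outrun ring closure. The fallback sets out from 11 and forms the two bonds in two separate operations. Alkenyllithium 14, made from 13 as in step 7, is transmetallated with anhydrous CeCl3 in THF at −78 °C. The less basic organocerium reagent adds to 11, and a cold quench with NH4Cl should allow isolation of 3-methyl-4-[(3R)-3-(tert-butyldimethylsilyloxy)-3-methylpent-4-enyl]-1-(2,6,6-trimethylcyclohex-1-enyl)cyclobut-2-en-1-ol F1. Deprotonation of this alcohol with KH and 18-crown-6 in THF at −78 °C to rt then triggers the ring expansion on its own. The more dissociated potassium alkoxide should accelerate both the 4π opening and the 6π closure, with the same stereochemical course. This comes back to the route at 18 (with its partner diastereomer, as in the main route).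

In step 9 the second reduction may stall at hydroxy ketone 20, may deliver the new hydrogen to the α-face and give the axial 6β-alcohol, or the SmI2/H2O couple may attack the allylic C13–O bond. The fallback sets out from 19 and moves the reduction behind the desilylation, so that C13 carries an alkoxide that cannot leave. n-Bu4NF in THF at 40 °C should give (13R)-13-hydroxy-7α,8α-epoxylabd-14-en-6-one F2. Li in liquid NH3/THF at −78 °C, then EtOH and NH4Cl, should open the epoxy ketone and reduce the ketone to the equatorial alcohol (dissolving-metal reduction under thermodynamic control). This comes back to the route at 22, which is still accompanied by its partner diastereomer and is purified as in step 10.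

In step 10 the two triols differ only in the relation between the remote C13 centre and the decalin, so they may co-crystallize or co-elute. The fallback sets out from 21 (as the pair obtained in step 9) and distinguishes the two series at the ring carbinol C6, whose configuration is opposite in the two. Lipase-catalysed transesterification (Candida rugosa lipase or Burkholderia cepacia lipase, vinyl acetate, tert-butyl methyl ether, 40 °C) should follow the usual preference of lipases for the (R)-configured secondary carbinol. It would then acetylate the antipodal-decalin partner to (13R)-6-acetoxy-13-(tert-butyldimethylsilyloxy)labd-14-en-8-ol with all five ring stereocentres inverted F3 and leave the (6S)-carbinol of 21 free. Ester and diol are then separated on silica, and the route is rejoined at 21, which is desilylated as in step 10 without further separation.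

Further compounds
F1 | step 7 | 3-methyl-4-[(3R)-3-(tert-butyldimethylsilyloxy)-3-methylpent-4-enyl]-1-(2,6,6-trimethylcyclohex-1-enyl)cyclobut-2-en-1-ol (hydroxyl cis to the side chain) | C=C[C@](C)(O[Si](C)(C)C(C)(C)C)CCC1C(C)=CC1(O)C2=C(C)CCCC2(C)C
F2 | step 9 | (13R)-13-hydroxy-7α,8α-epoxylabd-14-en-6-one | C=C[C@](C)(O)CC[C@@H]1[C@@]2(C)CCCC(C)(C)[C@@H]2C(=O)[C@@H]3[C@@]1(C)O3
F3 | step 10 | (13R)-6-acetoxy-13-(tert-butyldimethylsilyloxy)labd-14-en-8-ol with all five ring stereocentres inverted (6-O-acetate of the antipodal-decalin partner of 21) | C=C[C@](C)(O[Si](C)(C)C(C)(C)C)CC[C@H]1[C@]2(C)CCCC(C)(C)[C@H]2[C@H](OC(C)=O)C[C@]1(C)O
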